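**Retrosynthetic overview**
1. Last step: the second carbocycle of the decalin (ring 1) is closed by cation–olefin cyclisation of a tertiary carbinol onto the (E)-9,10-alkene; 1,2-H and 1,2-Me shifts and loss of a methyl proton in the same cascade deliver C9, C10 and the exocyclic methylene.
2. The cyclisation precursor is cut at C8–C9 (B-alkyl Suzuki–Miyaura coupling) into a cyclohexenyl vinyl iodide (fragment 1) and a vinyl-1,2-dioxane (fragment 2).
3. Fragment 2: the 1,2-dioxane is closed by conjugate addition of a C6 hydroperoxide (a hydroperoxy ketal from ozonolysis in MeOH) to an (E)-2-methyl-2-enoate; the C6 carbon substituent is then introduced through the peroxycarbenium ion, cis to the C3 side chain.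
4. Fragment 1: the cyclohexene (ring 2) is bought as a p-menthadienol; a Claisen rearrangement sets C12 cis to C17, followed by alkyne formation, carboalumination–iodination and Markovnikov hydration.
5. Ring order: cyclohexene ring 2 (terpene pool) → 1,2-dioxane (step 7) → decalin ring 1 (step 10).

Assumption 1: the presumed biosynthesis is taken as (a) conjugate addition of a C6 hydroperoxide to the Δ2-enoate for the 1,2-dioxane and (b) for the decalin a terpinyl-type cyclohexene whose exocyclic C18 cation is trapped by the 9,10-alkene, then 1,2-H (C9→C10) and 1,2-Me (C18→C9) shifts and loss of a methyl proton; carbons carry norsesterterpene numbers (C1 ester carbon, C3 and C6 dioxane carbons, C9 quaternary and C10 secondary-methyl decalin carbons, C12 and C17 ring-fusion carbons, C18 the methylidene-bearing carbon).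

Assumption 2: dienol 1, the enantiomer of the (1S,4R)-dienol made in bulk for cannabinoid synthesis, is purchasable (it is made the same way from (S)-limonene oxide).

**Route**

Step 1
Reactants: 1 (1R,4S)-1-methyl-4-(prop-1-en-2-yl)cyclohex-2-en-1-ol
Product: 3 2-[(1R,6S)-3-methyl-6-(prop-1-en-2-yl)cyclohex-2-en-1-yl]acetaldehyde, via allyl vinyl ether 2 (not isolated)
Conditions: EtOCH=CH2 (solvent), Hg(OAc)2 (10 mol%), 35 °C; then PhMe, sealed tube, 140 °C
Reagents that add atoms: ethyl vinyl ether, C=COCC
Why: Mercury-catalysed vinyl exchange gives the tertiary allyl vinyl ether and the Claisen [3,3] rearrangement transfers the C–O bond suprafacially into a C–C bond at the far allylic carbon, so the CH2CHO group enters on the face that carried the hydroxyl group, cis to the isopropenyl group (C12 set as R from the purchased C17 centre), the reacting conformer having a pseudoaxial C–O bond and a pseudoequatorial isopropenyl group.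

Step 2
Reactants: 3 2-[(1R,6S)-3-methyl-6-(prop-1-en-2-yl)cyclohex-2-en-1-yl]acetaldehyde
Product: 4 (3R,4S)-1-methyl-4-(prop-1-en-2-yl)-3-(prop-2-yn-1-yl)cyclohex-1-ene
Conditions: dimethyl (1-diazo-2-oxopropyl)phosphonate, K2CO3, MeOH, 0 °C → rt
Reagents that add atoms: dimethyl (1-diazo-2-oxopropyl)phosphonate, COP(=O)(OC)C(=[N+]=[N-])C(C)=O
Why: Ohira–Bestmann (Seyferth–Gilbert) homologation turns the aldehyde into the terminal alkyne under mild K2CO3/MeOH conditions, and since the α-carbon is a CH2 group no stereocentre can epimerise.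

Step 3
Reactants: 4 (3R,4S)-1-methyl-4-(prop-1-en-2-yl)-3-(prop-2-yn-1-yl)cyclohex-1-ene
Product: 6 (3R,4S)-3-[(2E)-3-iodo-2-methylprop-2-en-1-yl]-1-methyl-4-(prop-1-en-2-yl)cyclohex-1-ene, via alkenylalane 5 (not isolated)
Conditions: Me3Al, Cp2ZrCl2 (25 mol%), CH2Cl2, 0 °C → rt; then I2, THF, −30 °C
Reagents that add atoms: trimethylaluminium, C[Al](C)C; iodine, [I][I]
Why: Negishi zirconium-catalysed carboalumination adds Me and Al syn across the terminal alkyne with Me at the internal carbon and iodinolysis proceeds with retention, which fixes the (E)-trisubstituted geometry of the future 9,10-alkene, while the 1,1-disubstituted and trisubstituted alkenes do not react.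

Step 4
Reactants: 6 (3R,4S)-3-[(2E)-3-iodo-2-methylprop-2-en-1-yl]-1-methyl-4-(prop-1-en-2-yl)cyclohex-1-ene
Product: 7 2-[(1S,2R)-2-[(2E)-3-iodo-2-methylprop-2-en-1-yl]-4-methylcyclohex-3-en-1-yl]propan-2-ol
Conditions: Co(acac)2 (20 mol%), PhSiH3, O2 (1 atm), THF/iPrOH, rt
Reagents that add atoms: dioxygen, O=O
Why: Mukaiyama hydration (cobalt hydride hydrogen-atom transfer, O2 capture of the tertiary radical, reduction of the peroxide) is selective for the 1,1-disubstituted alkene over the trisubstituted ring alkene and the iodoalkene and gives the Markovnikov tertiary alcohol that later serves as the C18 cation precursor, with no stereocentre formed.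

Step 5
Reactants: 8 2-methylhexa-1,5-diene; 9 methyl methacrylate
Product: 10 methyl (2E)-2,6-dimethylhepta-2,6-dienoate
Conditions: second-generation Hoveyda–Grubbs catalyst (3 mol%), excess 9, CH2Cl2, 40 °C
Reagents that add atoms: none
Why: Olefin cross-metathesis joins the monosubstituted alkene of 8 with excess methyl methacrylate to the thermodynamically preferred (E)-2-methyl-2-enoate, the 1,1-disubstituted alkene of 8 staying a spectator.

Step 6
Reactants: 10 methyl (2E)-2,6-dimethylhepta-2,6-dienoate
Product: 11 methyl (2E)-6-hydroperoxy-6-methoxy-2-methylhept-2-enoate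
Conditions: O3, CH2Cl2/MeOH (4:1), −78 °C; N2 purge
Reagents that add atoms: ozone, [O-][O+]=O; methanol, CO
Why: Ozonolysis with alcohol trapping: ozone cleaves the electron-rich 1,1-disubstituted alkene and spares the electron-poor enoate, the carbonyl oxide forms on the more substituted carbon and is captured by methanol as the α-methoxy hydroperoxide, whose new ketal centre (both configurations) is erased in step 8.

Step 7
Reactants: 11 methyl (2E)-6-hydroperoxy-6-methoxy-2-methylhept-2-enoate
Product: 12 methyl (2S)-2-[(3R)-6-methoxy-6-methyl-1,2-dioxan-3-yl]propanoate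
Conditions: chiral bifunctional iminophosphorane–thiourea organocatalyst (10 mol%), Et2O, −20 °C
Reagents that add atoms: none
Why: Proposed new method: the hydroperoxy ketal (pKa about 12) is deprotonated by the chiral superbase, which also hydrogen-bonds the ester, so the 6-exo peroxy-Michael closure is expected to be face-selective at C3 (R, catalyst antipode chosen by screening), and the enolate is protonated anti to the new C–O bond across the (E)-alkene, which gives the (2S,3R) pair; the closest known reactions are the achiral amine-mediated cyclisation of hydroperoxy ketals onto enoates and iminophosphorane-catalysed enantioselective oxa- and sulfa-Michael additions to unactivated unsaturated esters.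

Step 8
Reactants: 12 methyl (2S)-2-[(3R)-6-methoxy-6-methyl-1,2-dioxan-3-yl]propanoate
Product: 13 methyl (2S)-2-[(3R,6S)-6-ethenyl-6-methyl-1,2-dioxan-3-yl]propanoate
Conditions: CH2=CHBF3K, BF3·OEt2, CH2Cl2/MeCN, −40 °C
Reagents that add atoms: potassium vinyltrifluoroborate, C=C[B-](F)(F)F.[K+]
Why: Proposed new method: BF3 ionises the methoxy group to the cyclic peroxycarbenium ion (both ketal epimers converge) and the vinyl group is delivered from the vinyldifluoroborane formed in the flask along the axial trajectory of the half-chair that has the C3 side chain pseudoequatorial, which places vinyl cis to the side chain (C6 set, S by CIP for the vinyl compound); the closest known reactions are Lewis-acid allylation of cyclic peroxyketals through peroxycarbenium ions and BF3-promoted coupling of potassium organotrifluoroborates with acetals.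

Step 9
Reactants: 13 methyl (2S)-2-[(3R,6S)-6-ethenyl-6-methyl-1,2-dioxan-3-yl]propanoate; 7 2-[(1S,2R)-2-[(2E)-3-iodo-2-methylprop-2-en-1-yl]-4-methylcyclohex-3-en-1-yl]propan-2-ol
Product: 15 methyl (2S)-2-[(3R,6R)-6-{(3E)-5-[(1R,6S)-6-(2-hydroxypropan-2-yl)-3-methylcyclohex-2-en-1-yl]-4-methylpent-3-en-1-yl}-6-methyl-1,2-dioxan-3-yl]propanoate, via alkylborane 14 (not isolated)
Conditions: 9-BBN, THF, 0 °C → rt; then 7, Pd(dppf)Cl2 (5 mol%), AsPh3, Cs2CO3, DMF/H2O, rt
Reagents that add atoms: none
Why: Anti-Markovnikov hydroboration of the vinyl group with 9-BBN followed by B-alkyl Suzuki–Miyaura coupling with the (E)-vinyl iodide forms the C8–C9 bond with retention of alkene geometry, dialkyl peroxides and esters being tolerated by the borane and by zerovalent palladium at room temperature; no stereocentre is touched (C6 becomes R only because the CIP priorities change).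

Step 10
Reactants: 15 methyl (2S)-2-[(3R,6R)-6-{(3E)-5-[(1R,6S)-6-(2-hydroxypropan-2-yl)-3-methylcyclohex-2-en-1-yl]-4-methylpent-3-en-1-yl}-6-methyl-1,2-dioxan-3-yl]propanoate
Product: 18 methyl (2S)-2-[(3R,6R)-6-methyl-6-{2-[(2R,3S,4aR,8aS)-2,3,6-trimethyl-1-methylidene-1,2,3,4,4a,7,8,8a-octahydronaphthalen-2-yl]ethyl}-1,2-dioxan-3-yl]propanoate, via cis-fused C10 cation 16 (not isolated), via rearranged C18 cation 17 (not isolated)
Conditions: SnCl4, 2,6-di-tert-butyl-4-methylpyridine, CH2Cl2, −78 → −40 °C
Reagents that add atoms: none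
Why: Proposed new method: SnCl4 ionises the tertiary alcohol (dialkyl peroxides and esters survive it at −78 °C) and the C18 cation is trapped 6-endo by the (E)-9,10-alkene through the chair that keeps the CMe2 unit equatorial on the cyclohexene, giving the cis-fused C10 cation with H9 axial and trans to the ring-fusion hydrogens; suprafacial antiperiplanar 1,2-H (C9→C10) and 1,2-Me (C18→C9) shifts then set C10 (S) and C9 (R), and the hindered pyridine removes a methyl proton from the C18 cation because C9 is quaternary and the only ring β-hydrogen (H17) lies near the nodal plane of the empty orbital, which gives the exocyclic methylene of the target; the closest known reactions are Lewis-acid cation–olefin polycyclisations and Wagner–Meerwein (Nametkin) methyl shifts in terpene backbone rearrangements.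

**Compound list**

1 | (1R,4S)-1-methyl-4-(prop-1-en-2-yl)cyclohex-2-en-1-ol (hydroxyl and isopropenyl on the same face) | C[C@]1(O)C=C[C@H](CC1)C(C)=C | starting material
2 | (3R,6S)-3-(ethenyloxy)-3-methyl-6-(prop-1-en-2-yl)cyclohex-1-ene | C[C@]1(OC=C)C=C[C@H](CC1)C(C)=C | intermediate (not isolated)
3 | 2-[(1R,6S)-3-methyl-6-(prop-1-en-2-yl)cyclohex-2-en-1-yl]acetaldehyde | O=CC[C@@H]1C=C(C)CC[C@@H]1C(C)=C | intermediate
4 | (3R,4S)-1-methyl-4-(prop-1-en-2-yl)-3-(prop-2-yn-1-yl)cyclohex-1-ene | C#CC[C@@H]1C=C(C)CC[C@@H]1C(C)=C | intermediate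
5 | dimethyl{(1E)-2-methyl-3-[(1R,6S)-3-methyl-6-(prop-1-en-2-yl)cyclohex-2-en-1-yl]prop-1-en-1-yl}alumane | C/C(C[C@@H]1C=C(C)CC[C@@H]1C(C)=C)=C\[Al](C)C | intermediate (not isolated)
6 | (3R,4S)-3-[(2E)-3-iodo-2-methylprop-2-en-1-yl]-1-methyl-4-(prop-1-en-2-yl)cyclohex-1-ene | C/C(C[C@@H]1C=C(C)CC[C@@H]1C(C)=C)=C\I | intermediate
7 | 2-[(1S,2R)-2-[(2E)-3-iodo-2-methylprop-2-en-1-yl]-4-methylcyclohex-3-en-1-yl]propan-2-ol | C/C(C[C@@H]1C=C(C)CC[C@@H]1C(C)(C)O)=C\I | intermediate
8 | 2-methylhexa-1,5-diene | C=CCCC(C)=C | starting material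
9 | methyl methacrylate | C=C(C)C(=O)OC | starting material
10 | methyl (2E)-2,6-dimethylhepta-2,6-dienoate | C=C(C)CC/C=C(\C)C(=O)OC | intermediate
11 | methyl (2E)-6-hydroperoxy-6-methoxy-2-methylhept-2-enoate (racemic at C6) | COC(C)(OO)CC/C=C(\C)C(=O)OC | intermediate
12 | methyl (2S)-2-[(3R)-6-methoxy-6-methyl-1,2-dioxan-3-yl]propanoate (both C6 epimers) | COC1(C)CC[C@H]([C@H](C)C(=O)OC)OO1 | intermediate
13 | methyl (2S)-2-[(3R,6S)-6-ethenyl-6-methyl-1,2-dioxan-3-yl]propanoate | C=C[C@]1(C)CC[C@H]([C@H](C)C(=O)OC)OO1 | intermediate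
14 | methyl (2S)-2-[(3R,6R)-6-[2-(9-borabicyclo[3.3.1]nonan-9-yl)ethyl]-6-methyl-1,2-dioxan-3-yl]propanoate | C(B1C2CCCC1CCC2)C[C@]1(C)CC[C@H]([C@H](C)C(=O)OC)OO1 | intermediate (not isolated)
15 | methyl (2S)-2-[(3R,6R)-6-{(3E)-5-[(1R,6S)-6-(2-hydroxypropan-2-yl)-3-methylcyclohex-2-en-1-yl]-4-methylpent-3-en-1-yl}-6-methyl-1,2-dioxan-3-yl]propanoate | C/C(C[C@@H]1C=C(C)CC[C@@H]1C(C)(C)O)=C\CC[C@]1(C)CC[C@H]([C@H](C)C(=O)OC)OO1 | intermediate
16 | cis-fused bicyclic C10 cation (C9–C18 bond formed, gem-dimethyl at C18, H9 axial) | C[C+]1C[C@@H]2C=C(C)CC[C@@H]2C(C)(C)[C@H]1CC[C@]1(C)CC[C@H]([C@H](C)C(=O)OC)OO1 | intermediate (not isolated)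
17 | rearranged C18 cation (after the 1,2-H and 1,2-Me shifts) | C[C+]1[C@H]2CCC(C)=C[C@H]2C[C@H](C)[C@@]1(C)CC[C@]1(C)CC[C@H]([C@H](C)C(=O)OC)OO1 | intermediate (not isolated)
18 | methyl (2S)-2-[(3R,6R)-6-methyl-6-{2-[(2R,3S,4aR,8aS)-2,3,6-trimethyl-1-methylidene-1,2,3,4,4a,7,8,8a-octahydronaphthalen-2-yl]ethyl}-1,2-dioxan-3-yl]propanoate (CNP0144520.2) | C=C1[C@H]2CCC(C)=C[C@H]2C[C@H](C)[C@@]1(C)CC[C@]1(C)CC[C@H]([C@H](C)C(=O)OC)OO1 | target

**Step count**

Total: 10 steps. Longest linear sequence: 6 steps (1 → 3 → 4 → 6 → 7 → 15 → 18; the sequence through fragment 2, 8 → 10 → 11 → 12 → 13 → 15 → 18, is equally long).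

**Three steps most likely to fail**

Step 10 (cascade). Nothing pulls the shifts forward thermodynamically: the C10 cation may simply lose a proton, the peroxide oxygen on C6 may intercept it, or the exocyclic alkene may isomerise under acid. The fallback sets out from 6 and returns at 18. Oxidative cleavage of the isopropenyl group of 6 (OsO4 cat., NaIO4, 2,6-lutidine, dioxane/H2O; the 1,1-disubstituted alkene is the least hindered) gives iodo ketone F1. F1 is coupled with alkylborane 14 as in step 9 to give keto ester F2. SnCl4 at −78 °C then activates the ketone, the 9,10-alkene adds to C18 (carbonyl–olefin cyclisation of the Prins type) and the zwitterion undergoes the same 1,2-H and 1,2-Me shifts, now ended irreversibly by re-formation of the C18 carbonyl group (semipinacol), giving decalone F3. Non-basic methylenation of F3 (Zn, CH2Br2, TiCl4), chosen because an ylide would threaten the ester and the peroxide, gives 18.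

Step 7 (asymmetric peroxy-Michael closure). The α-methyl enoate is a sluggish acceptor and catalyst control with a hydroperoxy-ketal nucleophile is unproven. The fallback sets out from 8 and returns at 12. Cross-metathesis of 8 with methacrolein gives dienal F4 and ozonolysis in MeOH gives hydroperoxy ketal enal F5. A 9-amino-9-deoxy-epi-cinchona primary amine salt then forms the iminium ion of the α-branched enal (a substrate class for which this activation is established); the tethered hydroperoxide adds to C3 and the enamine is protonated under catalyst control, giving dioxanyl propanal F6. Pinnick oxidation gives dioxanyl propanoic acid F7, and TMSCHN2 converts F7 into 12.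

Step 8 (vinyl transfer to the peroxycarbenium ion). Vinyl transfer may be slow, and the tertiary allylic peroxide product can re-ionise under BF3 and scramble C6. The fallback sets out from 12 and returns at 15. TMSOTf and tributyl(ethynyl)stannane give ethynyl dioxane F8 (small sp nucleophile, axial attack; the propargylic peroxide re-ionises less readily). Sonogashira coupling of F8 with 7 (Pd(PPh3)2Cl2, CuI, iPr2NH) gives enyne F9. Diimide (2-nitrobenzenesulfonylhydrazide, Et3N) reduces the alkyne through the cis-disubstituted alkene to the saturated C7–C8 link without touching the trisubstituted alkenes, which gives 15.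

Further compounds
F1 | step 10 | 1-[(1S,2R)-2-[(2E)-3-iodo-2-methylprop-2-en-1-yl]-4-methylcyclohex-3-en-1-yl]ethan-1-one | C/C(C[C@@H]1C=C(C)CC[C@@H]1C(C)=O)=C\I
F2 | step 10 | methyl (2S)-2-[(3R,6R)-6-{(3E)-5-[(1R,6S)-6-acetyl-3-methylcyclohex-2-en-1-yl]-4-methylpent-3-en-1-yl}-6-methyl-1,2-dioxan-3-yl]propanoate | C/C(C[C@@H]1C=C(C)CC[C@@H]1C(C)=O)=C\CC[C@]1(C)CC[C@H]([C@H](C)C(=O)OC)OO1
F3 | step 10 | methyl (2S)-2-[(3R,6R)-6-methyl-6-{2-[(2R,3S,4aR,8aS)-2,3,6-trimethyl-1-oxo-1,2,3,4,4a,7,8,8a-octahydronaphthalen-2-yl]ethyl}-1,2-dioxan-3-yl]propanoate | O=C1[C@H]2CCC(C)=C[C@H]2C[C@H](C)[C@@]1(C)CC[C@]1(C)CC[C@H]([C@H](C)C(=O)OC)OO1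
F4 | step 7 | (2E)-2,6-dimethylhepta-2,6-dienal | C=C(C)CC/C=C(\C)C=O
F5 | step 7 | (2E)-6-hydroperoxy-6-methoxy-2-methylhept-2-enal | COC(C)(OO)CC/C=C(\C)C=O
F6 | step 7 | (2S)-2-[(3R)-6-methoxy-6-methyl-1,2-dioxan-3-yl]propanal | COC1(C)CC[C@H]([C@H](C)C=O)OO1
F7 | step 7 | (2S)-2-[(3R)-6-methoxy-6-methyl-1,2-dioxan-3-yl]propanoic acid | COC1(C)CC[C@H]([C@H](C)C(=O)O)OO1
F8 | step 8 | methyl (2S)-2-[(3R,6S)-6-ethynyl-6-methyl-1,2-dioxan-3-yl]propanoate | C#C[C@]1(C)CC[C@H]([C@H](C)C(=O)OC)OO1
F9 | step 8 | methyl (2S)-2-[(3R,6S)-6-{(3E)-5-[(1R,6S)-6-(2-hydroxypropan-2-yl)-3-methylcyclohex-2-en-1-yl]-4-methylpent-3-en-1-yn-1-yl}-6-methyl-1,2-dioxan-3-yl]propanoate | C/C(C[C@@H]1C=C(C)CC[C@@H]1C(C)(C)O)=C\C#C[C@]1(C)CC[C@H]([C@H](C)C(=O)OC)OO1
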